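**Retrosynthetic overview**
1. Phyltetralin ⇒ all-trans 1-aryl-2-vinyl-3-(methoxymethyl)tetralin: the C2 CH2OMe arm is carried as a vinyl group (cleave, reduce, methylate).
2. Vinyl tetralin ⇒ open-chain diaryl carbinol by cutting C1–C2. Ring B, the only ring made, closes when the γ-carbon (future C2) of a tethered (E)-allylsilane attacks the C1 cation.
3. Carbinol ⇒ veratraldehyde + an aryl bromide carrying the allylsilane side chain (Br/Li exchange); allylsilane ⇒ terminal alkene + allyltrimethylsilane (cross-metathesis).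
4. Future C3 ⇒ auxiliary-controlled α-alkylation of a crotonyl imide dienolate with 2-bromo-4,5-dimethoxybenzyl bromide. Ring A arrives with its bromine, so no ring halogenation is needed beside an alkene, and the vinyl group appears in the same step.
5. Feature used: C1 is benzylic to ring A (C6–OMe para to C8a) and to the 3,4-dimethoxyphenyl ring (4-OMe para), so a C1 carbinol ionises under mild acid; C3 then directs C2 and C1 through a chair.

Key step: step 7

Remark on numbering: tetralin numbering is used. C1 carries the aryl group, C2 and C3 the CH2OMe arms, C4 is the benzylic CH2; ring A is aromatic, ring B saturated.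
Assumption: the cross-metathesis product of step 5 is expected mainly as the (E) isomer. Any (Z) isomer is carried along, because both alkene geometries are predicted to give the same 2,3-trans ring closure.

**Route**

Step 1
Reactants: 1 (S)-4-benzyl-1,3-oxazolidin-2-one; 2 (E)-but-2-enoyl chloride (crotonyl chloride)
Product: 4 (S)-4-benzyl-3-[(E)-but-2-enoyl]-1,3-oxazolidin-2-one, via lithium oxazolidinide 3 (not isolated)
Conditions: n-BuLi, THF, −78 °C; then 2, −78 → 0 °C
Reagents that add atoms: none
Why: N-acylation of the lithiated oxazolidinone by an acid chloride (nucleophilic acyl substitution) is the standard way of loading this auxiliary and creates no stereocentre.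

Step 2
Reactants: 4 (S)-4-benzyl-3-[(E)-but-2-enoyl]-1,3-oxazolidin-2-one; 5 2-bromo-4,5-dimethoxybenzyl bromide
Product: 7 (S)-4-benzyl-3-[(S)-2-(2-bromo-4,5-dimethoxybenzyl)but-3-enoyl]-1,3-oxazolidin-2-one, via sodium dienolate 6 (not isolated)
Conditions: NaN(SiMe3)2, THF, −78 °C; then 5, −78 → −40 °C; AcOH quench at −78 °C
Reagents that add atoms: none
Why: Evans auxiliary alkylation run on the dienolate: γ-deprotonation gives the chelated (Z)-sodium dienolate, which the reactive benzylic bromide should alkylate at the α-carbon (deconjugative alkylation) on the face away from the C4 benzyl group, so that the future C3 is set as (S) and the vinyl group is unveiled in the same operation.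

Step 3
Reactants: 7 (S)-4-benzyl-3-[(S)-2-(2-bromo-4,5-dimethoxybenzyl)but-3-enoyl]-1,3-oxazolidin-2-one
Product: 8 (S)-2-(2-bromo-4,5-dimethoxybenzyl)but-3-en-1-ol
Conditions: LiBH4, H2O (1 equiv), Et2O, 0 °C
Reagents that add atoms: none
Why: Reductive cleavage of the N-acyl oxazolidinone with LiBH4 (hydride reduction at the exocyclic imide carbonyl) should release the primary alcohol and the intact auxiliary and, being non-basic, should leave the allylic stereocentre, the terminal alkene and the aryl bromide untouched.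

Step 4
Reactants: 8 (S)-2-(2-bromo-4,5-dimethoxybenzyl)but-3-en-1-ol
Product: 10 (S)-1-bromo-4,5-dimethoxy-2-[2-(methoxymethyl)but-3-en-1-yl]benzene, via sodium alkoxide 9 (not isolated)
Conditions: NaH, THF, 0 °C; then MeI, 0 °C → rt
Reagents that add atoms: iodomethane, CI
Why: Williamson ether synthesis (alkoxide 9 plus MeI, SN2) should methylate the only hydroxyl group, and no acidic C–H is present that could put the stereocentre at risk.

Step 5
Reactants: 10 (S)-1-bromo-4,5-dimethoxy-2-[2-(methoxymethyl)but-3-en-1-yl]benzene; 11 allyltrimethylsilane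
Product: 12 [(2E,4S)-5-(2-bromo-4,5-dimethoxyphenyl)-4-(methoxymethyl)pent-2-en-1-yl]trimethylsilane
Conditions: 11 (4 equiv), second-generation Grubbs catalyst RuCl2(=CHPh)(H2IMes)(PCy3) (5 mol %), CH2Cl2, 40 °C
Reagents that add atoms: none
Why: Olefin cross-metathesis of the monosubstituted alkene with an excess of allyltrimethylsilane should give the 1,2-disubstituted allylsilane with the (E) isomer favoured by the allylic branch, while the aryl bromide, the ethers and the stereocentre are inert to the ruthenium carbene.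

Step 6
Reactants: 12 [(2E,4S)-5-(2-bromo-4,5-dimethoxyphenyl)-4-(methoxymethyl)pent-2-en-1-yl]trimethylsilane; 13 veratraldehyde (3,4-dimethoxybenzaldehyde)
Product: 15 (3,4-dimethoxyphenyl){4,5-dimethoxy-2-[(2S,3E)-2-(methoxymethyl)-5-(trimethylsilyl)pent-3-en-1-yl]phenyl}methanol (both carbinol epimers), via aryllithium 14 (not isolated)
Conditions: n-BuLi, THF, −78 °C; then 13, −78 °C; H2O quench
Reagents that add atoms: none
Why: Bromine–lithium exchange on the aryl bromide at −78 °C is far faster than any attack of n-BuLi on the allylsilane or the ethers, and the aryllithium then adds to the aldehyde (1,2-carbonyl addition); the carbinol centre forms without control, which is harmless because step 7 erases it.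

Step 7
Reactants: 15 (3,4-dimethoxyphenyl){4,5-dimethoxy-2-[(2S,3E)-2-(methoxymethyl)-5-(trimethylsilyl)pent-3-en-1-yl]phenyl}methanol
Product: 18 (1R,2S,3S)-1-(3,4-dimethoxyphenyl)-2-ethenyl-6,7-dimethoxy-3-(methoxymethyl)-1,2,3,4-tetrahydronaphthalene, via diarylmethyl cation 16 (not isolated), via β-silyl cation 17 (not isolated)
Conditions: Bi(OTf)3 (5 mol %), CH2Cl2 (0.01 M), −40 → 0 °C
Reagents that add atoms: none
Why: Catalytic Bi(OTf)3 should ionise the doubly benzylic carbinol (either epimer) to the diarylmethyl cation 16, whose charge is shared by the para-methoxy groups of both rings (C6–OMe of ring A and the 4-OMe of the pendant ring); the γ-carbon of the allylsilane then bonds to C1 to give the β-silyl cation 17, which sheds the silyl group to leave the vinyl group on C2. The closest known reaction type is the intramolecular Hosomi–Sakurai reaction (allylsilane-terminated cation–olefin cyclization), and bis(methoxyphenyl)methyl cations made from their carbinols under this kind of acid catalysis are standard partners for allylsilanes. Ring B closes by forming C1–C2 as a six-membered ring, exo with respect to the allylsilane double bond (6-exo-trig), through a chair-like transition state. C2 is controlled by C3: the C3–H bond eclipses the double bond to avoid allylic strain and CH2OMe lies equatorial, so the cation meets the alkene face that places the new vinyl group equatorial and trans to CH2OMe. C1 is controlled by the shape of the planar cation, in which the 3,4-dimethoxyphenyl group points towards H8 and away from the C4 tether, so it ends pseudo-equatorial and trans to the vinyl group. The step needs attack by the γ-carbon to outrun protodesilylation and intermolecular capture of the cation, which the very easy ionisation (catalytic acid at low temperature), the six-membered tether and high dilution should secure.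

Step 8
Reactants: 18 (1R,2S,3S)-1-(3,4-dimethoxyphenyl)-2-ethenyl-6,7-dimethoxy-3-(methoxymethyl)-1,2,3,4-tetrahydronaphthalene
Product: 20 (1R,2S,3S)-1-(3,4-dimethoxyphenyl)-6,7-dimethoxy-3-(methoxymethyl)-1,2,3,4-tetrahydronaphthalene-2-carbaldehyde, via vicinal diol 19 (not isolated)
Conditions: OsO4 (2 mol %), NaIO4, 2,6-lutidine, dioxane–H2O, rt
Reagents that add atoms: osmium tetroxide OsO4, O=[Os](=O)(=O)=O; sodium periodate NaIO4, [Na+].[O-]I(=O)(=O)=O (terminal oxidant that supplies the oxygen through OsO4)
Why: Lemieux–Johnson oxidation, in which catalytic OsO4 should dihydroxylate the only alkene and NaIO4 cleave diol 19 to the aldehyde while re-forming OsO4, with 2,6-lutidine buffering the medium; C2 already holds its most stable, all-equatorial arrangement, so enolisation has nothing to gain.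

Step 9
Reactants: 20 (1R,2S,3S)-1-(3,4-dimethoxyphenyl)-6,7-dimethoxy-3-(methoxymethyl)-1,2,3,4-tetrahydronaphthalene-2-carbaldehyde
Product: 21 [(1R,2S,3S)-1-(3,4-dimethoxyphenyl)-6,7-dimethoxy-3-(methoxymethyl)-1,2,3,4-tetrahydronaphthalen-2-yl]methanol
Conditions: NaBH4, MeOH, 0 °C
Reagents that add atoms: none
Why: Hydride reduction of the aldehyde with NaBH4 should give the primary alcohol cleanly, since no other reducible group is present and prompt reduction limits any epimerisation at C2.

Step 10
Reactants: 21 [(1R,2S,3S)-1-(3,4-dimethoxyphenyl)-6,7-dimethoxy-3-(methoxymethyl)-1,2,3,4-tetrahydronaphthalen-2-yl]methanol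
Product: 23 phyltetralin [(1R,2S,3S)-1-(3,4-dimethoxyphenyl)-6,7-dimethoxy-2,3-bis(methoxymethyl)-1,2,3,4-tetrahydronaphthalene], via sodium alkoxide 22 (not isolated)
Conditions: NaH, THF, 0 °C; then MeI, rt
Reagents that add atoms: iodomethane, CI
Why: Williamson ether synthesis (alkoxide 22 plus MeI, SN2) should install the second methyl ether and finish the target without touching any stereocentre.

**Compound list**
1 | (S)-4-benzyl-1,3-oxazolidin-2-one | O=C1OC[C@H](Cc2ccccc2)N1 | starting material
2 | (E)-but-2-enoyl chloride | C/C=C/C(Cl)=O | starting material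
3 | lithium salt of 1 (not isolated) | O=C1OC[C@H](Cc2ccccc2)[N-]1.[Li+] | intermediate
4 | (S)-4-benzyl-3-[(E)-but-2-enoyl]-1,3-oxazolidin-2-one | C/C=C/C(=O)N1[C@@H](Cc2ccccc2)COC1=O | intermediate
5 | 2-bromo-4,5-dimethoxybenzyl bromide | BrCc1cc(OC)c(OC)cc1Br | starting material
6 | sodium (Z)-dienolate of 4 (not isolated) | C=C/C=C(\[O-])N1[C@@H](Cc2ccccc2)COC1=O.[Na+] | intermediate
7 | (S)-4-benzyl-3-[(S)-2-(2-bromo-4,5-dimethoxybenzyl)but-3-enoyl]-1,3-oxazolidin-2-one | O=C([C@H](C=C)Cc1cc(OC)c(OC)cc1Br)N1[C@@H](Cc2ccccc2)COC1=O | intermediate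
8 | (S)-2-(2-bromo-4,5-dimethoxybenzyl)but-3-en-1-ol | OC[C@H](C=C)Cc1cc(OC)c(OC)cc1Br | intermediate
9 | sodium alkoxide of 8 (not isolated) | [O-]C[C@H](C=C)Cc1cc(OC)c(OC)cc1Br.[Na+] | intermediate
10 | (S)-1-bromo-4,5-dimethoxy-2-[2-(methoxymethyl)but-3-en-1-yl]benzene | COC[C@H](C=C)Cc1cc(OC)c(OC)cc1Br | intermediate
11 | allyltrimethylsilane | C=CC[Si](C)(C)C | starting material
12 | [(2E,4S)-5-(2-bromo-4,5-dimethoxyphenyl)-4-(methoxymethyl)pent-2-en-1-yl]trimethylsilane | COC[C@H](/C=C/C[Si](C)(C)C)Cc1cc(OC)c(OC)cc1Br | intermediate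
13 | veratraldehyde (3,4-dimethoxybenzaldehyde) | COc1ccc(C=O)cc1OC | starting material
14 | aryllithium from 12 (not isolated) | COC[C@H](/C=C/C[Si](C)(C)C)Cc1cc(OC)c(OC)cc1[Li] | intermediate
15 | (3,4-dimethoxyphenyl){4,5-dimethoxy-2-[(2S,3E)-2-(methoxymethyl)-5-(trimethylsilyl)pent-3-en-1-yl]phenyl}methanol, both carbinol epimers | COC[C@H](/C=C/C[Si](C)(C)C)Cc1cc(OC)c(OC)cc1C(O)c1ccc(OC)c(OC)c1 | intermediate
16 | diarylmethyl cation from 15, written as its triflate ion pair (not isolated) | COC[C@H](/C=C/C[Si](C)(C)C)Cc1cc(OC)c(OC)cc1[CH+]c1ccc(OC)c(OC)c1.[O-]S(=O)(=O)C(F)(F)F | intermediate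
17 | cyclised β-silyl cation, written as its triflate ion pair (not isolated) | COC[C@H]1Cc2cc(OC)c(OC)cc2[C@@H](c2ccc(OC)c(OC)c2)[C@@H]1[CH+]C[Si](C)(C)C.[O-]S(=O)(=O)C(F)(F)F | intermediate
18 | (1R,2S,3S)-1-(3,4-dimethoxyphenyl)-2-ethenyl-6,7-dimethoxy-3-(methoxymethyl)-1,2,3,4-tetrahydronaphthalene | COC[C@H]1Cc2cc(OC)c(OC)cc2[C@@H](c2ccc(OC)c(OC)c2)[C@@H]1C=C | intermediate
19 | vicinal diol from 18, both carbinol epimers (not isolated) | COC[C@H]1Cc2cc(OC)c(OC)cc2[C@@H](c2ccc(OC)c(OC)c2)[C@@H]1C(O)CO | intermediate
20 | (1R,2S,3S)-1-(3,4-dimethoxyphenyl)-6,7-dimethoxy-3-(methoxymethyl)-1,2,3,4-tetrahydronaphthalene-2-carbaldehyde | COC[C@H]1Cc2cc(OC)c(OC)cc2[C@@H](c2ccc(OC)c(OC)c2)[C@@H]1C=O | intermediate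
21 | [(1R,2S,3S)-1-(3,4-dimethoxyphenyl)-6,7-dimethoxy-3-(methoxymethyl)-1,2,3,4-tetrahydronaphthalen-2-yl]methanol | COC[C@H]1Cc2cc(OC)c(OC)cc2[C@@H](c2ccc(OC)c(OC)c2)[C@@H]1CO | intermediate
22 | sodium alkoxide of 21 (not isolated) | COC[C@H]1Cc2cc(OC)c(OC)cc2[C@@H](c2ccc(OC)c(OC)c2)[C@@H]1C[O-].[Na+] | intermediate
23 | phyltetralin, (1R,2S,3S)-1-(3,4-dimethoxyphenyl)-6,7-dimethoxy-2,3-bis(methoxymethyl)-1,2,3,4-tetrahydronaphthalene | COC[C@H]1Cc2cc(OC)c(OC)cc2[C@@H](c2ccc(OC)c(OC)c2)[C@@H]1COC | target

**Totals**
Total step count: 10. Longest linear sequence: 10 steps (1 → 23); the route is linear, and 2, 5, 11 and 13 enter as purchased reagents.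

**Steps most likely to fail**

Step 7 (key ring closure). After ionisation the cation may be captured with poor facial control at C1, or the allylsilane may be protonated and lose its silyl group before the ring closes. The fallback sets out from 12 and comes back at 18. Bromine–lithium exchange on 12 (n-BuLi, THF, −78 °C) and quenching with DMF would give 2-[(2S,3E)-2-(methoxymethyl)-5-(trimethylsilyl)pent-3-en-1-yl]-4,5-dimethoxybenzaldehyde F1. SnCl4 in CH2Cl2 at −78 °C would then bring about the intramolecular Hosomi–Sakurai allylation of the aldehyde, forming C1–C2 through the same chair and giving the 2,3-trans alcohol (2R,3S)-2-ethenyl-6,7-dimethoxy-3-(methoxymethyl)-1,2,3,4-tetrahydronaphthalen-1-ol F2, whose C1 configuration is irrelevant. F2 would finally be ionised with catalytic FeCl3 in CH2Cl2 in the presence of veratrole (1,2-dimethoxybenzene). In this benzylic Friedel–Crafts arylation the arene should bond through its 4-position to C1 on the face opposite the C2 vinyl group, giving 18. The ring is thus closed onto an aldehyde and the aryl group is brought in afterwards, so the C1 configuration no longer depends on the folding of a diarylmethyl cation.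

Step 5 (cross-metathesis). Metathesis at the branched allylic carbon may be sluggish, the silane may be consumed by self-metathesis, and control of the alkene geometry may be incomplete. The fallback sets out from 10 and comes back at 18. Oxidative cleavage of 10 (catalytic OsO4, NaIO4, 2,6-lutidine) would give (R)-2-(2-bromo-4,5-dimethoxybenzyl)-3-methoxypropanal F3, to be used at once and cold because its α-centre is epimerisable. Wittig olefination with Ph3P=CHCH2SiMe3 (from Ph3P=CH2 and ICH2SiMe3, then n-BuLi; THF, −78 °C) would give the geometrically defined [(2Z,4S)-5-(2-bromo-4,5-dimethoxyphenyl)-4-(methoxymethyl)pent-2-en-1-yl]trimethylsilane F4. Bromine–lithium exchange and addition to 13 as in step 6 would give (3,4-dimethoxyphenyl){4,5-dimethoxy-2-[(2S,3Z)-2-(methoxymethyl)-5-(trimethylsilyl)pent-3-en-1-yl]phenyl}methanol F5. Under the conditions of step 7 this should close to 18, because in the (Z) series allylic strain holds the C3–H bond in the alkene plane still more firmly and the same chair places the vinyl group trans to CH2OMe.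

Step 2 (dienolate alkylation). The dienolate may be alkylated at its γ-carbon, or base may return the double bond of the product into conjugation and destroy the new stereocentre. The fallback sets out from 1 and comes back at 10. The vinyl group is carried masked as a 2-(phenylsulfanyl)ethyl group, so that an ordinary saturated imide enolate is alkylated. Acylation of 1 with commercial 4-(phenylsulfanyl)butanoic acid (pivaloyl chloride, Et3N, LiCl, THF) would give (S)-4-benzyl-3-[4-(phenylsulfanyl)butanoyl]-1,3-oxazolidin-2-one F6. Enolisation with NaN(SiMe3)2 and alkylation with 5, with the same facial course, would give (S)-4-benzyl-3-[(S)-2-(2-bromo-4,5-dimethoxybenzyl)-4-(phenylsulfanyl)butanoyl]-1,3-oxazolidin-2-one F7. LiBH4 would give (S)-2-(2-bromo-4,5-dimethoxybenzyl)-4-(phenylsulfanyl)butan-1-ol F8, and NaH with MeI would give 1-bromo-4,5-dimethoxy-2-[(2S)-2-(methoxymethyl)-4-(phenylsulfanyl)butyl]benzene F9. NaIO4 (MeOH–H2O, 0 °C) would give 1-bromo-4,5-dimethoxy-2-[(2S)-2-(methoxymethyl)-4-(phenylsulfinyl)butyl]benzene F10, and thermal syn-elimination of benzenesulfenic acid (xylene, CaCO3, 140 °C) would unveil the terminal alkene of 10.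

**Further compounds**
F1 | step 7 | 2-[(2S,3E)-2-(methoxymethyl)-5-(trimethylsilyl)pent-3-en-1-yl]-4,5-dimethoxybenzaldehyde | COC[C@H](/C=C/C[Si](C)(C)C)Cc1cc(OC)c(OC)cc1C=O
F2 | step 7 | (2R,3S)-2-ethenyl-6,7-dimethoxy-3-(methoxymethyl)-1,2,3,4-tetrahydronaphthalen-1-ol, both C1 epimers | COC[C@H]1Cc2cc(OC)c(OC)cc2C(O)[C@@H]1C=C
F3 | step 5 | (R)-2-(2-bromo-4,5-dimethoxybenzyl)-3-methoxypropanal | COC[C@H](C=O)Cc1cc(OC)c(OC)cc1Br
F4 | step 5 | [(2Z,4S)-5-(2-bromo-4,5-dimethoxyphenyl)-4-(methoxymethyl)pent-2-en-1-yl]trimethylsilane | COC[C@H](/C=C\C[Si](C)(C)C)Cc1cc(OC)c(OC)cc1Br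
F5 | step 5 | (3,4-dimethoxyphenyl){4,5-dimethoxy-2-[(2S,3Z)-2-(methoxymethyl)-5-(trimethylsilyl)pent-3-en-1-yl]phenyl}methanol, both carbinol epimers | COC[C@H](/C=C\C[Si](C)(C)C)Cc1cc(OC)c(OC)cc1C(O)c1ccc(OC)c(OC)c1
F6 | step 2 | (S)-4-benzyl-3-[4-(phenylsulfanyl)butanoyl]-1,3-oxazolidin-2-one | O=C(CCCSc1ccccc1)N1[C@@H](Cc2ccccc2)COC1=O
F7 | step 2 | (S)-4-benzyl-3-[(S)-2-(2-bromo-4,5-dimethoxybenzyl)-4-(phenylsulfanyl)butanoyl]-1,3-oxazolidin-2-one | O=C([C@H](CCSc1ccccc1)Cc1cc(OC)c(OC)cc1Br)N1[C@@H](Cc2ccccc2)COC1=O
F8 | step 2 | (S)-2-(2-bromo-4,5-dimethoxybenzyl)-4-(phenylsulfanyl)butan-1-ol | OC[C@H](CCSc1ccccc1)Cc1cc(OC)c(OC)cc1Br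
F9 | step 2 | 1-bromo-4,5-dimethoxy-2-[(2S)-2-(methoxymethyl)-4-(phenylsulfanyl)butyl]benzene | COC[C@H](CCSc1ccccc1)Cc1cc(OC)c(OC)cc1Br
F10 | step 2 | 1-bromo-4,5-dimethoxy-2-[(2S)-2-(methoxymethyl)-4-(phenylsulfinyl)butyl]benzene, both sulfur epimers | COC[C@H](CCS(=O)c1ccccc1)Cc1cc(OC)c(OC)cc1Br
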